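## Retrosynthetic overview

1. Locants used throughout: δ-lactone O2–C1H2–C11a–C4a–C4(=C12)–C3(=O); carbocycle C4a–C5–C6–C7(OH)(CH3)–C8–C9–C10–C11(=CH2)–C11a with the epoxide on C8–C9; side chain C12H=, C13(OAc), C14–C15 epoxide. The target is (4aS,7S,8R,9R,11aR,13S,14R) with an E C4=C12 bond.
2. Feature: the two trigonal ring carbons C4 and C11 lie para to each other across C4a–C11a and C9–C10. A notional C4–C9 bond closes a cyclohexane-1,4-dione ring (C4, C4a, C11a, C11, C10, C9) and leaves the oxygenated C8 one bond from C9, that is 1,3 to C4. The nine-membered ring is therefore the periphery of a bicyclo[4.3.1]decane-2,10-dione and is set free by retro-Claisen scission of C4–C9.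
3. Ring order: six-membered template from dearomatised 4-methoxyphenol (C11a by rhodium-catalysed ethenyl addition, C4a by alkylation with the (S)-citramalate iodide and kinetic protonation; cis on the template corresponds to the trans ring fusion of the target), then the seven-membered bridge by C8–C9 aldol and oxidation, the nine-membered ring by the fragmentation, a temporary γ-lactone, the δ-lactone by cyclocarbonylation of a C4≡C12 alkynol, and finally both epoxides.
4. Further disconnections: C8 ketone to enol triflate to cis C8=C9; ethenyl to C1H2OH; C11 ketal to methylene; C4 ester to alkyne; C12–C13 by asymmetric alkynylation of 3-methylbut-2-enal; C3 from CO; hydroxyl-directed epoxidations; acetate last.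

Key step: step 14

Remark (assumption): (S)-BINAP is taken to select the same enone face as in cyclohexenone, and (S,S)-ProPhenol to deliver the alkynyl group to the Si face of the aldehyde; if either sense proves opposite, the antipodal ligand is used.

## Route

Step 1
Reactants: 1 (S)-citramalic acid
Product: 2 2-[(4S)-2,2,4-trimethyl-5-oxo-1,3-dioxolan-4-yl]acetic acid
Conditions: 2,2-dimethoxypropane (excess), TsOH·H2O (5 mol%), rt
Reagents that add atoms: 2,2-dimethoxypropane, COC(C)(C)OC
Why: Acid-catalysed transketalisation ties the tertiary hydroxyl and its adjacent carboxyl into the five-membered dioxolanone, which leaves the distal carboxyl (future C5) free and does not touch the stereocentre (future C7).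

Step 2
Reactants: 2 2-[(4S)-2,2,4-trimethyl-5-oxo-1,3-dioxolan-4-yl]acetic acid
Product: 3 (5S)-5-(2-hydroxyethyl)-2,2,5-trimethyl-1,3-dioxolan-4-one
Conditions: BH3·SMe2 (1.2 equiv), THF, 0 °C → rt; MeOH quench
Reagents that add atoms: none
Why: Borane reduces a free carboxylic acid far faster than the dioxolanone carbonyl (chemoselective acid reduction), so only the future C5 becomes a primary alcohol.

Step 3
Reactants: 3 (5S)-5-(2-hydroxyethyl)-2,2,5-trimethyl-1,3-dioxolan-4-one
Product: 4 (5S)-5-(2-iodoethyl)-2,2,5-trimethyl-1,3-dioxolan-4-one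
Conditions: I2, PPh3, imidazole, CH2Cl2, 0 °C → rt
Reagents that add atoms: iodine, II
Why: Appel-type iodination of the primary alcohol proceeds under near-neutral conditions that leave the dioxolanone intact and remove the hydroxyl before it can translactonise.

Step 4
Reactants: 4 (5S)-5-(2-iodoethyl)-2,2,5-trimethyl-1,3-dioxolan-4-one
Product: 5 methyl (2S)-2-hydroxy-4-iodo-2-methylbutanoate
Conditions: TsOH·H2O (10 mol%), MeOH, 40 °C
Reagents that add atoms: methanol, CO
Why: Acid-catalysed methanolysis (transesterification) of the acyl ketal releases acetone and gives the methyl ester with the tertiary hydroxyl free, no base being present that could displace the iodide.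

Step 5
Reactants: 5 methyl (2S)-2-hydroxy-4-iodo-2-methylbutanoate
Product: 6 methyl (2S)-4-iodo-2-methyl-2-(triethylsilyloxy)butanoate
Conditions: Et3SiOTf, 2,6-lutidine, CH2Cl2, −78 → 0 °C
Reagents that add atoms: triethylsilyl trifluoromethanesulfonate, CC[Si](CC)(CC)OS(=O)(=O)C(F)(F)F
Why: Silyl triflate with a hindered pyridine base silylates even a tertiary α-hydroxy ester, giving the C5–C8 fragment with C7 protected.

Step 6
Reactants: 7 4-methoxyphenol
Product: 8 4,4-dimethoxycyclohexa-2,5-dien-1-one
Conditions: PhI(OAc)2, MeOH, 0 °C → rt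
Reagents that add atoms: methanol, CO
Why: Oxidative dearomatisation with the hypervalent iodine reagent generates a phenoxenium-type species that methanol traps at the para carbon, giving the quinone monoketal whose two enones are the handles for C11a, C4a and C9.

Step 7
Reactants: 8 4,4-dimethoxycyclohexa-2,5-dien-1-one
Product: 9 (5S)-5-ethenyl-4,4-dimethoxycyclohex-2-en-1-one
Conditions: [RhCl(C2H4)2]2 (2.5 mol%), (S)-BINAP (5.5 mol%), 2-ethenyl-4,4,5,5-tetramethyl-1,3,2-dioxaborolane (1.1 equiv), KOH (0.5 equiv, aq.), 1,4-dioxane, 40 °C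
Reagents that add atoms: 2-ethenyl-4,4,5,5-tetramethyl-1,3,2-dioxaborolane, C=CB1OC(C)(C)C(C)(C)O1
Why: Hayashi–Miyaura rhodium-catalysed asymmetric 1,4-addition desymmetrises the dienone, the (S)-BINAP–rhodium ethenyl species choosing the enone face that should give the 5S centre (future C11a, whose ethenyl CH is the future C1), while limiting the boronate and the added bulk next to the ketal hold back a second addition.

Step 8
Reactants: 9 (5S)-5-ethenyl-4,4-dimethoxycyclohex-2-en-1-one and 6 methyl (2S)-4-iodo-2-methyl-2-(triethylsilyloxy)butanoate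
Product: 11 methyl (2S)-4-[(1R,6R)-6-ethenyl-5,5-dimethoxy-2-oxocyclohex-3-en-1-yl]-2-methyl-2-(triethylsilyloxy)butanoate, via lithium dienolate 10 (not isolated)
Conditions: LiN(iPr)2 (1.05 equiv), THF, −78 °C; then 6 (1.2 equiv), HMPA (4 equiv), −78 → −20 °C
Reagents that add atoms: none
Why: Kinetic deprotonation at the only sp3 α-carbon gives the cross-conjugated dienolate, whose SN2 alkylation by the primary iodide forms C4a–C5 anti to the ethenyl group (trans product expected), a relationship that is corrected in the next step so its selectivity is not critical.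

Step 9
Reactants: 11 methyl (2S)-4-[(1R,6R)-6-ethenyl-5,5-dimethoxy-2-oxocyclohex-3-en-1-yl]-2-methyl-2-(triethylsilyloxy)butanoate
Product: 13 methyl (2S)-4-[(1S,6R)-6-ethenyl-5,5-dimethoxy-2-oxocyclohex-3-en-1-yl]-2-methyl-2-(triethylsilyloxy)butanoate, via lithium dienolate 12 (not isolated)
Conditions: LiN(iPr)2 (1.2 equiv), THF, −78 °C; then 2,6-di-tert-butyl-4-methylphenol (2 equiv) in THF, −78 °C; aq. NH4Cl at −78 °C
Reagents that add atoms: none
Why: Kinetic protonation of the C4a enolate, in which A(1,2) strain holds the C11a ethenyl group pseudo-axial, should deliver the proton anti to that group and so place the side chain cis to it, the relationship that the C4–C9 bridge of the template translates into the trans C4a/C11a fusion of the target, with the hindered ester surviving the short exposure at −78 °C and any trans isomer being recycled through this step.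

Step 10
Reactants: 13 methyl (2S)-4-[(1S,6R)-6-ethenyl-5,5-dimethoxy-2-oxocyclohex-3-en-1-yl]-2-methyl-2-(triethylsilyloxy)butanoate
Product: 14 methyl (2S)-4-[(1S,6R)-2-(dimethylphenylsilyloxy)-6-ethenyl-5,5-dimethoxycyclohex-2-en-1-yl]-2-methyl-2-(triethylsilyloxy)butanoate
Conditions: [(Ph3P)CuH]6 (5 mol%), PhMe2SiH (1.3 equiv), PhMe, 0 °C → rt
Reagents that add atoms: dimethylphenylsilane, C[SiH](C)c1ccccc1
Why: Copper hydride-catalysed 1,4-hydrosilylation of the enone gives the enol silane regiospecifically toward C9 without base, which fixes the labile C4a centre, masks the C4 ketone for the next reduction and leaves the isolated ethenyl group and the ester untouched.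

Step 11
Reactants: 14 methyl (2S)-4-[(1S,6R)-2-(dimethylphenylsilyloxy)-6-ethenyl-5,5-dimethoxycyclohex-2-en-1-yl]-2-methyl-2-(triethylsilyloxy)butanoate
Product: 15 (2S)-4-[(1S,6R)-2-(dimethylphenylsilyloxy)-6-ethenyl-5,5-dimethoxycyclohex-2-en-1-yl]-2-methyl-2-(triethylsilyloxy)butanal
Conditions: iBu2AlH (1.1 equiv), CH2Cl2, −78 °C; MeOH, then aq. potassium sodium tartrate
Reagents that add atoms: none
Why: Partial reduction of the α-silyloxy, α-quaternary ester stops at the chelated aluminium hemiacetal at −78 °C and releases the non-enolisable C8 aldehyde on work-up, the enol silane being inert to the hydride.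

Step 12
Reactants: 15 (2S)-4-[(1S,6R)-2-(dimethylphenylsilyloxy)-6-ethenyl-5,5-dimethoxycyclohex-2-en-1-yl]-2-methyl-2-(triethylsilyloxy)butanal
Product: 17 7-ethenyl-2-hydroxy-8,8-dimethoxy-3-methyl-3-(triethylsilyloxy)bicyclo[4.3.1]decan-10-one, via silyl ether 16 (not isolated)
Conditions: Bu4N[Ph3SiF2] (10 mol%), THF, −78 → −40 °C; then PPTS (0.2 equiv), MeOH, 0 °C
Reagents that add atoms: none
Why: Fluoride-catalysed aldol addition of the enol silane (Noyori–Kuwajima variant of the Mukaiyama aldol) generates the C9 enolate regiospecifically, which closes the bridge onto the C8 aldehyde in a 7-(enolendo)-exo-trig mode through the conformer with the side chain axial, the tether forcing the new C9–C8 bond cis to C4a–C5, silyl transfer to the aldolate preventing retro-aldol, the C8 carbinol configuration being irrelevant and methanolic PPTS then removing only the secondary silyl group.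

Step 13
Reactants: 17 7-ethenyl-2-hydroxy-8,8-dimethoxy-3-methyl-3-(triethylsilyloxy)bicyclo[4.3.1]decan-10-one
Product: 18 7-ethenyl-8,8-dimethoxy-3-methyl-3-(triethylsilyloxy)bicyclo[4.3.1]decane-2,10-dione
Conditions: Dess–Martin periodinane (1.5 equiv), NaHCO3, CH2Cl2, 0 °C → rt
Reagents that add atoms: none
Why: Dess–Martin oxidation converts both C8 epimers into the bridged 1,3-diketone under buffered, non-nucleophilic conditions that trigger neither retro-aldol nor premature retro-Claisen cleavage.

Step 14
Reactants: 18 7-ethenyl-8,8-dimethoxy-3-methyl-3-(triethylsilyloxy)bicyclo[4.3.1]decane-2,10-dione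
Product: 19 methyl 9-ethenyl-8,8-dimethoxy-4-methyl-5-oxo-4-(triethylsilyloxy)cyclononane-1-carboxylate
Conditions: NaOMe (0.3 equiv), MeOH/THF (4:1), 0 °C
Reagents that add atoms: methanol (delivered as sodium methoxide), CO
Why: Methoxide adds to the bridging C4 carbonyl and the tetrahedral alkoxide collapses by breaking C4–C9, the electron pair passing into the C8 carbonyl as its enolate, which methanol protonates at C9 with return of methoxide, so that C4 becomes the methyl ester on C4a. The closest known reaction is the alkoxide-induced retro-Claisen (retro-Dieckmann) cleavage of bridged bicyclic 1,3-diketones, as in bicyclo[3.3.1]nonane-2,9-diones opening to 4-oxocyclooctanecarboxylates, of which 18 is the next homologue. No ring is closed by a cyclisation: the nine-membered ring C4a–C5–C6–C7–C8–C9–C10–C11–C11a already exists as the periphery of the bicycle and is released when the one-carbon bridge is cut. No stereocentre is created, C9 becoming a methylene group, and C4a, C7 and C11a are carried over, the sub-stoichiometric base at 0 °C being chosen so that C4a, now α to the ester, is not epimerised. The step needs cleavage of C4–C9 and not of C8–C9 (which would return a cyclohexanone keto ester): C4 is the strained one-carbon-bridge ketone whose rehybridisation relieves angle strain and the dipole repulsion of the 1,3-dicarbonyl, whereas C8 is flanked by the quaternary C7 carrying methyl and OSiEt3, and from the C4 adduct only C9 can depart as a stabilised carbanion because C4a has no carbonyl neighbour. The driving force is the conversion of a non-enolisable bridged β-diketone, strained further by the C11 ketal inside the bicycle, into an ester and a simple ketone.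

Step 15
Reactants: 19 methyl 9-ethenyl-8,8-dimethoxy-4-methyl-5-oxo-4-(triethylsilyloxy)cyclononane-1-carboxylate
Product: 21 methyl 9-ethenyl-8,8-dimethoxy-4-methyl-4-(triethylsilyloxy)-5-(trifluoromethanesulfonyloxy)cyclonon-5-ene-1-carboxylate (ring-cis C8=C9), via potassium enolate 20 (not isolated)
Conditions: KN(SiMe3)2 (1.1 equiv), THF, −78 °C; then PhNTf2, −78 → 0 °C
Reagents that add atoms: N-phenylbis(trifluoromethanesulfonimide), O=S(=O)(N(c1ccccc1)S(=O)(=O)C(F)(F)F)C(F)(F)F
Why: The C8 ketone can enolise only toward C9 because C7 is quaternary and is more acidic than the ester, the nine-membered enolate should form with the unstrained ring-cis geometry, and O-triflation fixes it as the enol triflate.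

Step 16
Reactants: 21 ring-cis C8 enol triflate
Product: 24 trans-fused γ-lactone (C4(=O)–O–C1H2 across C4a/C11a) carrying the C8 enol triflate, the C11 dimethyl ketal and C7–OSiEt3, via ozonide 22 (not isolated), via hydroxy ester 23 (not isolated)
Conditions: O3, CH2Cl2/MeOH (5:1), −78 °C (Sudan Red 7B end-point); NaBH4, −78 → 0 °C; work-up, then PPTS (cat.), PhMe, 40 °C
Reagents that add atoms: ozone, [O-][O+]=O
Why: Ozonolysis should take the monosubstituted ethenyl group much faster than the triflate-deactivated C8=C9 bond, borohydride reduces the ozonide directly to the C1 alcohol so that the epimerisable β-methoxy aldehyde is never handled, and lactonisation onto the neighbouring ester masks C1–OH and C4 together without touching C4a or C11a.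

Step 17
Reactants: 24 γ-lactone enol triflate with C11 dimethyl ketal
Product: 25 γ-lactone enol triflate with C11 ketone
Conditions: PPTS (0.2 equiv), acetone/H2O (10:1), rt
Reagents that add atoms: water, O
Why: Mild acid-catalysed ketal hydrolysis unveils the C11 ketone while the enol triflate blocks migration of the C8=C9 bond into conjugation and the absence of base avoids epimerisation at C11a and E1cB loss of the C1 carboxylate.

Step 18
Reactants: 25 γ-lactone enol triflate with C11 ketone
Product: 26 γ-lactone enol triflate with C11 methylene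
Conditions: Zn, CH2Br2, TiCl4 (pre-formed reagent), THF/CH2Cl2, 0 °C → rt
Reagents that add atoms: dibromomethane, BrCBr
Why: Takai–Lombardo methylenation with the non-basic geminal dizinc reagent converts the ketone and not the lactone into the exocyclic methylene group without enolising C11a.

Step 19
Reactants: 26 γ-lactone enol triflate with C11 methylene
Product: 27 γ-lactone with cis C8=C9, C11=CH2 and C7–OSiEt3
Conditions: Pd(OAc)2 (5 mol%), PPh3 (10 mol%), HCO2H (2 equiv), Bu3N (3 equiv), DMF, 60 °C
Reagents that add atoms: none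
Why: Palladium-catalysed formate reduction of the enol triflate (oxidative addition, formate decarboxylation, reductive elimination) replaces OTf by hydrogen with retention and so gives the Z C8=C9 alkene required for the cis epoxide.

Step 20
Reactants: 27 γ-lactone with cis C8=C9 and C11=CH2
Product: 28 lactol (C4 hemiacetal, anomer mixture)
Conditions: iBu2AlH (1.1 equiv), CH2Cl2, −78 °C; aq. potassium sodium tartrate
Reagents that add atoms: none
Why: Half-reduction of the γ-lactone stops at the aluminium hemiacetal at −78 °C and gives the lactol as a masked C4 aldehyde.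

Step 21
Reactants: 28 lactol
Product: 29 [(6Z)-2-ethynyl-5-methyl-9-methylidene-5-(triethylsilyloxy)cyclonon-6-en-1-yl]methanol (ethynyl on C4a, CH2OH on C11a, trans)
Conditions: dimethyl (1-diazo-2-oxopropyl)phosphonate (1.5 equiv), K2CO3, MeOH, 0 °C → rt
Reagents that add atoms: dimethyl (1-diazo-2-oxopropyl)phosphonate, CC(=O)C(=[N+]=[N-])P(=O)(OC)OC
Why: Seyferth–Gilbert homologation with the Ohira–Bestmann reagent acts on the open hydroxy aldehyde form of the lactol, the alkylidene carbene rearranging by 1,2-hydrogen shift to the terminal alkyne (new carbon C12) and freeing C1–OH in the same operation, the mild carbonate base being expected to leave C4a intact.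

Step 22
Reactants: 29 hydroxy alkyne
Product: 30 C1 triethylsilyl ether of 29
Conditions: Et3SiCl, imidazole, CH2Cl2, 0 °C
Reagents that add atoms: chlorotriethylsilane, CC[Si](Cl)(CC)CC
Why: Silylation of the primary alcohol removes the acidic proton that would otherwise consume the zinc reagent and perturb the catalyst of the next step.

Step 23
Reactants: 30 C1 triethylsilyl ether of 29 and 31 3-methylbut-2-enal
Product: 33 (3R)-5-methyl-1-[ring]hex-4-en-1-yn-3-ol, the 13R propargylic alcohol of 30, via zinc alkynylide 32 (not isolated)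
Conditions: (S,S)-ProPhenol (20 mol%), Me2Zn (3 equiv), Ph3P=O (40 mol%), PhMe, 0 °C → rt; 31 (2 equiv)
Reagents that add atoms: none
Why: Trost zinc–ProPhenol alkynylation forms C12–C13 by addition of the methylzinc alkynylide to the enal inside the dinuclear zinc complex, which binds both partners and should deliver the alkynyl group to the Si face to set 13R under reagent control.

Step 24
Reactants: 33 13R propargylic alcohol
Product: 34 C13 tert-butyldimethylsilyl ether of 33
Conditions: tBuMe2SiCl, imidazole, DMF, rt
Reagents that add atoms: tert-butylchlorodimethylsilane, CC(C)(C)[Si](C)(C)Cl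
Why: Silylation protects the doubly activated (propargylic and allylic) carbinol against ionisation and against competing as a nucleophile under the Lewis-acidic carbonylation conditions.

Step 25
Reactants: 34 tris-silyl ether
Product: 35 C1 alcohol (C13–OSitBuMe2 and C7–OSiEt3 retained)
Conditions: PPTS (0.1 equiv), MeOH/CH2Cl2 (1:1), 0 °C
Reagents that add atoms: none
Why: Acid-catalysed methanolysis removes the unhindered primary triethylsilyl ether much faster than the secondary tert-butyldimethylsilyl and the tertiary triethylsilyl ethers.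

Step 26
Reactants: 35 C1 alcohol
Product: 36 (E)-α-alkylidene δ-lactone (O2–C3(=O)–C4(=C12H)) with C13–OSitBuMe2 and C7–OSiEt3
Conditions: PdCl2(PPh3)2 (10 mol%), SnCl2 (10 mol%), CO (7 atm), MeCN, 70 °C
Reagents that add atoms: carbon monoxide, [C-]#[O+]
Why: Norton cyclocarbonylation converts C1–OH and CO into a divalent palladium alkoxycarbonyl that adds syn across C4≡C12 in a 6-exo-dig mode with the acyl carbon (C3) on C4, and protonolysis of the vinyl–palladium bond with retention leaves the C12 hydrogen cis to the carbonyl, which is the E geometry of the target.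

Step 27
Reactants: 36 (E)-α-alkylidene δ-lactone bis-silyl ether
Product: 37 7,13-diol with cis C8=C9, C14=C15 and C11=CH2
Conditions: HF·pyridine, pyridine, THF, 0 °C → rt
Reagents that add atoms: none
Why: Buffered hydrogen fluoride cleaves both silyl ethers by fluoride attack at silicon without the basic conditions that could deprotonate C4a through the alkylidene lactone.

Step 28
Reactants: 37 7,13-diol
Product: 38 8,9:14,15-bis-epoxy 7,13-diol (13-deacetyl target)
Conditions: VO(acac)2 (15 mol%), tBuOOH (3 equiv, in decane), CH2Cl2, 0 °C → rt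
Reagents that add atoms: tert-butyl hydroperoxide, CC(C)(C)OO
Why: Vanadium-catalysed hydroxyl-directed epoxidation should deliver oxygen from the C7 vanadate to the cis C8=C9 bond on the face of the hydroxyl (syn epoxy alcohol, as known for medium-ring allylic alcohols) and from the C13 vanadate to C14=C15 through the conformer that avoids A(1,3) strain with the cis methyl of C15 (threo, 14R), while C11=CH2 has no allylic hydroxyl and the electron-poor C4=C12 is unreactive.

Step 29
Reactants: 38 8,9:14,15-bis-epoxy 7,13-diol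
Product: 39 target, (4aS,7S,8R,9R,11aR,13S,14R)-13-acetate
Conditions: Ac2O, pyridine, DMAP (cat.), CH2Cl2, 0 °C
Reagents that add atoms: acetic anhydride, CC(=O)OC(C)=O
Why: Nucleophile-catalysed acylation takes the secondary C13 hydroxyl and leaves the tertiary C7 hydroxyl free.

## Compound list

1 | (S)-citramalic acid, (2S)-2-hydroxy-2-methylbutanedioic acid | OC(=O)[C@@](C)(O)CC(=O)O | starting material
2 | 2-[(4S)-2,2,4-trimethyl-5-oxo-1,3-dioxolan-4-yl]acetic acid | CC1(C)OC(=O)[C@](C)(CC(=O)O)O1 | intermediate
3 | (5S)-5-(2-hydroxyethyl)-2,2,5-trimethyl-1,3-dioxolan-4-one | CC1(C)OC(=O)[C@](C)(CCO)O1 | intermediate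
4 | (5S)-5-(2-iodoethyl)-2,2,5-trimethyl-1,3-dioxolan-4-one | CC1(C)OC(=O)[C@](C)(CCI)O1 | intermediate
5 | methyl (2S)-2-hydroxy-4-iodo-2-methylbutanoate | COC(=O)[C@@](C)(O)CCI | intermediate
6 | methyl (2S)-4-iodo-2-methyl-2-(triethylsilyloxy)butanoate | COC(=O)[C@@](C)(O[Si](CC)(CC)CC)CCI | intermediate
7 | 4-methoxyphenol | COc1ccc(O)cc1 | starting material
8 | 4,4-dimethoxycyclohexa-2,5-dien-1-one | COC1(OC)C=CC(=O)C=C1 | intermediate
9 | (5S)-5-ethenyl-4,4-dimethoxycyclohex-2-en-1-one | O=C1C=CC(OC)(OC)[C@H](C=C)C1 | intermediate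
10 | cross-conjugated lithium dienolate of 9 (C4–OLi, C4=C4a) | [Li+].[O-]C1=C[C@@H](C=C)C(OC)(OC)C=C1 | intermediate (not isolated)
11 | methyl (2S)-4-[(1R,6R)-6-ethenyl-5,5-dimethoxy-2-oxocyclohex-3-en-1-yl]-2-methyl-2-(triethylsilyloxy)butanoate (side chain trans to ethenyl) | O=C1C=CC(OC)(OC)[C@H](C=C)[C@H]1CC[C@](C)(O[Si](CC)(CC)CC)C(=O)OC | intermediate
12 | cross-conjugated lithium dienolate of 11 | [Li+].[O-]C1=C(CC[C@](C)(O[Si](CC)(CC)CC)C(=O)OC)[C@@H](C=C)C(OC)(OC)C=C1 | intermediate (not isolated)
13 | methyl (2S)-4-[(1S,6R)-6-ethenyl-5,5-dimethoxy-2-oxocyclohex-3-en-1-yl]-2-methyl-2-(triethylsilyloxy)butanoate (side chain cis to ethenyl) | O=C1C=CC(OC)(OC)[C@H](C=C)[C@@H]1CC[C@](C)(O[Si](CC)(CC)CC)C(=O)OC | intermediate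
14 | methyl (2S)-4-[(1S,6R)-2-(dimethylphenylsilyloxy)-6-ethenyl-5,5-dimethoxycyclohex-2-en-1-yl]-2-methyl-2-(triethylsilyloxy)butanoate | C[Si](C)(c1ccccc1)OC1=CCC(OC)(OC)[C@H](C=C)[C@@H]1CC[C@](C)(O[Si](CC)(CC)CC)C(=O)OC | intermediate
15 | (2S)-4-[(1S,6R)-2-(dimethylphenylsilyloxy)-6-ethenyl-5,5-dimethoxycyclohex-2-en-1-yl]-2-methyl-2-(triethylsilyloxy)butanal | C[Si](C)(c1ccccc1)OC1=CCC(OC)(OC)[C@H](C=C)[C@@H]1CC[C@](C)(O[Si](CC)(CC)CC)C=O | intermediate
16 | 2-(dimethylphenylsilyloxy)-7-ethenyl-8,8-dimethoxy-3-methyl-3-(triethylsilyloxy)bicyclo[4.3.1]decan-10-one (C8 silyl ether of 17, C8 epimers) | O=C1[C@H]2CC[C@](C)(O[Si](CC)(CC)CC)C(O[Si](C)(C)c3ccccc3)[C@@H]1CC(OC)(OC)[C@@H]2C=C | intermediate (not isolated)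
17 | 7-ethenyl-2-hydroxy-8,8-dimethoxy-3-methyl-3-(triethylsilyloxy)bicyclo[4.3.1]decan-10-one (ethenyl on the face of the six-membered ring that carries the four-carbon bridge; C8 carbinol as epimer mixture) | O=C1[C@H]2CC[C@](C)(O[Si](CC)(CC)CC)C(O)[C@@H]1CC(OC)(OC)[C@@H]2C=C | intermediate
18 | 7-ethenyl-8,8-dimethoxy-3-methyl-3-(triethylsilyloxy)bicyclo[4.3.1]decane-2,10-dione (C4 and C8 ketones, C4–C9 bridge) | O=C1[C@H]2CC[C@](C)(O[Si](CC)(CC)CC)C(=O)[C@@H]1CC(OC)(OC)[C@@H]2C=C | intermediate
19 | methyl 9-ethenyl-8,8-dimethoxy-4-methyl-5-oxo-4-(triethylsilyloxy)cyclononane-1-carboxylate (ester on C4a and ethenyl on C11a trans) | COC(=O)[C@H]1CC[C@](C)(O[Si](CC)(CC)CC)C(=O)CCC(OC)(OC)[C@@H]1C=C | intermediate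
20 | potassium enolate of 19 (C8–OK, ring-cis C8=C9) | [K+].COC(=O)[C@H]1CC[C@](C)(O[Si](CC)(CC)CC)/C([O-])=C\CC(OC)(OC)[C@@H]1C=C | intermediate (not isolated)
21 | methyl 9-ethenyl-8,8-dimethoxy-4-methyl-4-(triethylsilyloxy)-5-(trifluoromethanesulfonyloxy)cyclonon-5-ene-1-carboxylate (ring-cis enol triflate) | COC(=O)[C@H]1CC[C@](C)(O[Si](CC)(CC)CC)/C(OS(=O)(=O)C(F)(F)F)=C\CC(OC)(OC)[C@@H]1C=C | intermediate
22 | ozonide (1,2,4-trioxolane) of the ethenyl group of 21 | COC(=O)[C@H]1CC[C@](C)(O[Si](CC)(CC)CC)/C(OS(=O)(=O)C(F)(F)F)=C\CC(OC)(OC)[C@@H]1C2OCOO2 | intermediate (not isolated)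
23 | C1 hydroxy ester (hydroxymethyl on C11a, methyl ester on C4a) | COC(=O)[C@H]1CC[C@](C)(O[Si](CC)(CC)CC)/C(OS(=O)(=O)C(F)(F)F)=C\CC(OC)(OC)[C@@H]1CO | intermediate (not isolated)
24 | trans-fused γ-lactone with C8 enol triflate, C11 dimethyl ketal, C7–OSiEt3 | O=C3[C@H]1CC[C@](C)(O[Si](CC)(CC)CC)/C(OS(=O)(=O)C(F)(F)F)=C\CC(OC)(OC)[C@@H]1CO3 | intermediate
25 | trans-fused γ-lactone with C8 enol triflate and C11 ketone | O=C3[C@H]1CC[C@](C)(O[Si](CC)(CC)CC)/C(OS(=O)(=O)C(F)(F)F)=C\CC(=O)[C@@H]1CO3 | intermediate
26 | trans-fused γ-lactone with C8 enol triflate and C11 methylene | O=C3[C@H]1CC[C@](C)(O[Si](CC)(CC)CC)/C(OS(=O)(=O)C(F)(F)F)=C\CC(=C)[C@@H]1CO3 | intermediate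
27 | trans-fused γ-lactone with cis C8=C9 and C11 methylene | O=C3[C@H]1CC[C@](C)(O[Si](CC)(CC)CC)/C=C\CC(=C)[C@@H]1CO3 | intermediate
28 | lactol of 27 (C4 hemiacetal, anomer mixture) | OC3[C@H]1CC[C@](C)(O[Si](CC)(CC)CC)/C=C\CC(=C)[C@@H]1CO3 | intermediate
29 | [(6Z)-2-ethynyl-5-methyl-9-methylidene-5-(triethylsilyloxy)cyclonon-6-en-1-yl]methanol | C#C[C@H]1CC[C@](C)(O[Si](CC)(CC)CC)/C=C\CC(=C)[C@@H]1CO | intermediate
30 | C1 triethylsilyl ether of 29 | C#C[C@H]1CC[C@](C)(O[Si](CC)(CC)CC)/C=C\CC(=C)[C@@H]1CO[Si](CC)(CC)CC | intermediate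
31 | 3-methylbut-2-enal | CC(C)=CC=O | starting material
32 | methylzinc alkynylide of 30 | C[Zn]C#C[C@H]1CC[C@](C)(O[Si](CC)(CC)CC)/C=C\CC(=C)[C@@H]1CO[Si](CC)(CC)CC | intermediate (not isolated)
33 | (3R)-5-methyl-1-[ring]hex-4-en-1-yn-3-ol, 13R propargylic alcohol of 30 | CC(C)=C[C@@H](O)C#C[C@H]1CC[C@](C)(O[Si](CC)(CC)CC)/C=C\CC(=C)[C@@H]1CO[Si](CC)(CC)CC | intermediate
34 | C13 tert-butyldimethylsilyl ether of 33 | CC(C)=C[C@@H](O[Si](C)(C)C(C)(C)C)C#C[C@H]1CC[C@](C)(O[Si](CC)(CC)CC)/C=C\CC(=C)[C@@H]1CO[Si](CC)(CC)CC | intermediate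
35 | C1 alcohol from 34 | CC(C)=C[C@@H](O[Si](C)(C)C(C)(C)C)C#C[C@H]1CC[C@](C)(O[Si](CC)(CC)CC)/C=C\CC(=C)[C@@H]1CO | intermediate
36 | (E)-α-alkylidene δ-lactone with C13–OSitBuMe2 and C7–OSiEt3 | C=C1C/C=C\[C@@](C)(O[Si](CC)(CC)CC)CC[C@@H]2/C(=C\[C@H](O[Si](C)(C)C(C)(C)C)C=C(C)C)C(=O)OC[C@@H]12 | intermediate
37 | 7,13-diol | C=C1C/C=C\[C@@](C)(O)CC[C@@H]2/C(=C\[C@H](O)C=C(C)C)C(=O)OC[C@@H]12 | intermediate
38 | 8,9:14,15-bis-epoxy 7,13-diol (13-deacetyl target) | C=C1C[C@H]2O[C@H]2[C@@](C)(O)CC[C@@H]2/C(=C\[C@H](O)[C@H]3OC3(C)C)C(=O)OC[C@@H]12 | intermediate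
39 | CNP0113449.2, (4aS,7S,8R,9R,11aR,13S,14R) in the locants of the overview | C=C1C[C@H]2O[C@H]2[C@@](C)(O)CC[C@@H]2/C(=C\[C@H](OC(C)=O)[C@H]3OC3(C)C)C(=O)OC[C@@H]12 | target

## Step count and risks

Total step count: 29. Longest linear sequence: 27 steps (steps 1–5, then 8–29).

**Step 14 (key step).** The risk is that methoxide adds to the C8 carbonyl, or that the C4 adduct reverts faster than it cleaves, so that scission of C8–C9 returns a six-membered keto ester; prolonged exposure to base could also epimerise C4a. The fallback separates carbonyl selection from fragmentation and sets out from diketone 18. NaBH4 in MeOH/CH2Cl2 at −78 °C should reduce the more exposed, strained bridging ketone irreversibly to the bridged ketol, 7-ethenyl-10-hydroxy-8,8-dimethoxy-3-methyl-3-(triethylsilyloxy)bicyclo[4.3.1]decan-2-one F1 (reduction at C8 instead would give back 17, which is recycled through step 13). Catalytic KOtBu in THF at 0 °C then opens F1 by retro-aldol cleavage of C4–C9 to the nine-membered keto aldehyde F2. Pinnick oxidation (NaClO2, NaH2PO4, 2-methylbut-2-ene, tBuOH/H2O) gives the keto acid F3, and Me3SiCHN2 in MeOH/PhMe gives the methyl ester, returning to the route at 19.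

**Step 12.** The risk is that the fluoride-generated enolate is protonated, or equilibrates to the C4a enolate, faster than it closes the strained seven-membered bridge, or that the aldolate reverts by retro-aldol before it is silylated. The fallback sets out from enol silane aldehyde 15. N-Bromosuccinimide in THF at −78 °C converts the enol silane into the α-bromo ketone aldehyde F4 (C9 epimers). SmI2 (2.2 equiv, THF, −78 °C) then generates the samarium enolate regiospecifically at C9 under aprotic, non-basic conditions and closes the bridge as a chelated trivalent samarium aldolate (intramolecular samarium Reformatsky reaction), returning to the route at ketol 17.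

**Step 26.** The risk is slow syn-acylpalladation of the hindered internal alkyne, with ionisation at C13 or C7 under the Lewis-acidic conditions taking over. The fallback divides the carbonylation into two known operations and sets out from alkynol 35. Cp2Zr(H)Cl (2.2 equiv, THF, rt) first forms the zirconium alkoxide of C1–OH, which should direct syn-hydrozirconation with zirconium on C4, and I2 at 0 °C gives the vinyl iodide F5 (iodine on C4 cis to the C12 hydrogen). Carbonylative lactonisation with Pd(PPh3)4 (5 mol%, zerovalent palladium), CO (1 atm) and Et3N in MeCN at 50 °C proceeds with retention of the alkene geometry and returns to the route at 36.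

## Further compounds

F1 | step 14 | 7-ethenyl-10-hydroxy-8,8-dimethoxy-3-methyl-3-(triethylsilyloxy)bicyclo[4.3.1]decan-2-one (C4 carbinol, either epimer) | OC1[C@H]2CC[C@](C)(O[Si](CC)(CC)CC)C(=O)[C@@H]1CC(OC)(OC)[C@@H]2C=C
F2 | step 14 | 9-ethenyl-8,8-dimethoxy-4-methyl-5-oxo-4-(triethylsilyloxy)cyclononane-1-carbaldehyde | O=C[C@H]1CC[C@](C)(O[Si](CC)(CC)CC)C(=O)CCC(OC)(OC)[C@@H]1C=C
F3 | step 14 | 9-ethenyl-8,8-dimethoxy-4-methyl-5-oxo-4-(triethylsilyloxy)cyclononane-1-carboxylic acid | OC(=O)[C@H]1CC[C@](C)(O[Si](CC)(CC)CC)C(=O)CCC(OC)(OC)[C@@H]1C=C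
F4 | step 12 | (2S)-4-[(1S,6R)-3-bromo-6-ethenyl-5,5-dimethoxy-2-oxocyclohexyl]-2-methyl-2-(triethylsilyloxy)butanal (C9 bromide, epimer mixture) | O=C1C(Br)CC(OC)(OC)[C@H](C=C)[C@@H]1CC[C@](C)(O[Si](CC)(CC)CC)C=O
F5 | step 26 | vinyl iodide from 35 (iodine on C4, hydrogen on C12, C13 cis to C4a) | CC(C)=C[C@@H](O[Si](C)(C)C(C)(C)C)/C=C(I)\[C@H]1CC[C@](C)(O[Si](CC)(CC)CC)/C=C\CC(=C)[C@@H]1CO
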